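**Retrosynthetic overview**
1. The target is a cis-fused cyclobutane/cyclohexa-1,3-diene (bicyclo[4.2.0]octa-2,4-diene, C5–C12) carrying the (E)-2-methylbutenyl carbinol (C1–C4) and joined through an (E)-propenyl unit (C13=C14) to a 2-oxabicyclo[2.2.1]heptane-3,5-dione (C1′–C7′).
2. Enabling feature: C5–C12 carry methyl groups on every second carbon (C5, C7, C9, C11), the C6–C11 fusion is cis and the cyclobutane carbons C5 and C12 bear trans carbon substituents. The two rings are therefore the 8π(con)/6π(dis) valence isomer of a linear (5E,7Z,9Z,11E)-tetraene.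
3. Disconnections: C6–C11 and C5–C12 (electrocyclic), then C8–C9 (Stille coupling of Z-alkenylstannane 9 with Z-alkenyl iodide 22). 9 comes from propargyl alcohol; 22 from a β-ketoimide anti-aldol with (S)-2-methylglycidal, lactonisation, epoxide-opening C-alkylation, two Wittig homologations and a Stork–Zhao olefination.
4. Stereochemical relay: the C4 carbinol is carried as its 4S epimer to steer the helical sense of the electrocyclization, then corrected to 4R by oxidation and CBS reduction.
5. Ring order: δ-lactone ring, then cyclopentanone ring (completing the oxabicycle), then the transient cyclooctatriene, then cyclohexadiene and cyclobutane in one bond formation; the cyclobutane is the last ring completed.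

Key step: step 16

Assumption: locants C1–C14 follow the polyketide chain (C1 = butenyl methyl, C4 = carbinol carbon, C5/C6/C11/C12 = cyclobutane) and primed locants are those of the 2-oxabicyclo[2.2.1]heptane; the facial senses of the (−)-MIB alkenylzinc addition and of the β-ketoimide anti-aldol are taken from the accepted transition-state models, and the enantiomeric ligand would be used if the former proved opposite, while the latter is secured by choosing whichever auxiliary enantiomer leads to 17.

**Step 1**
Reactants: 1 prop-2-yn-1-ol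
Product: 3 (Z)-3-iodo-2-methylprop-2-en-1-ol, via alkenylmagnesium alkoxide 2 (not isolated)
Conditions: MeMgBr (2.5 equiv), CuI (10 mol%), THF, −10 °C to rt; then I2, −10 °C; aq. work-up
Reagents that add atoms: methylmagnesium bromide C[Mg]Br; iodine II
Why: Cu-catalysed anti-carbomagnesiation of the propargylic alkoxide places Mg cis to CH2O through a five-membered chelate, and iodinolysis with retention fixes the Z geometry of the future C7=C8 alkene.

**Step 2**
Reactants: 3 (Z)-3-iodo-2-methylprop-2-en-1-ol
Product: 5 ethyl (2E,4Z)-5-iodo-2,4-dimethylpenta-2,4-dienoate, via (Z)-3-iodo-2-methylprop-2-enal 4 (not isolated)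
Conditions: MnO2 (15 equiv), Ph3P=C(Me)CO2Et (1.3 equiv), CH2Cl2, rt, dark
Reagents that add atoms: ethyl 2-(triphenylphosphoranylidene)propanoate CCOC(=O)C(C)=P(c1ccccc1)(c1ccccc1)c1ccccc1
Why: tandem allylic oxidation/Wittig olefination traps the isomerisation-prone Z-iodoenal as it forms, and the stabilised ylide gives the E-trisubstituted enoate (future C5=C6).

**Step 3**
Reactants: 5 ethyl (2E,4Z)-5-iodo-2,4-dimethylpenta-2,4-dienoate
Product: 6 (2E,4Z)-5-iodo-2,4-dimethylpenta-2,4-dien-1-ol
Conditions: DIBAL-H (i-Bu2AlH, 2.5 equiv), CH2Cl2, −78 °C; aq. KNaC4H4O6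
Reagents that add atoms: none
Why: 1,2-reduction of the conjugated ester by the aluminium hydride at low temperature leaves the vinyl iodide and both alkene geometries untouched.

**Step 4**
Reactants: 6 (2E,4Z)-5-iodo-2,4-dimethylpenta-2,4-dien-1-ol
Product: 7 (2E,4Z)-5-iodo-2,4-dimethylpenta-2,4-dienal
Conditions: MnO2 (15 equiv), CH2Cl2, rt, dark
Reagents that add atoms: none
Why: chemoselective allylic oxidation with MnO2 gives the dienal without Z/E isomerisation.

**Step 5**
Reactants: 7 (2E,4Z)-5-iodo-2,4-dimethylpenta-2,4-dienal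
Product: 8 (2E,4S,5E,7Z)-8-iodo-3,5,7-trimethylocta-2,5,7-trien-4-ol
Conditions: 2-butyne, Cy2BH, toluene, 0 °C to rt; Me2Zn, −78 °C; (−)-MIB [(2S)-3-exo-morpholinoisoborneol] (5 mol%), then 7, −20 to 0 °C; aq. work-up
Reagents that add atoms: 2-butyne CC#CC
Why: syn-hydroboration of 2-butyne and B-to-Zn exchange give the (E)-but-2-en-2-ylzinc reagent (E geometry of C2=C3), and the amino-alcohol-catalysed asymmetric alkenylzinc addition attacks the Si face of the enal to set 4S, the vinyl iodide being inert to organozincs.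

**Step 6**
Reactants: 8 (2E,4S,5E,7Z)-8-iodo-3,5,7-trimethylocta-2,5,7-trien-4-ol
Product: 9 (2E,4S,5E,7Z)-3,5,7-trimethyl-8-(trimethylstannyl)octa-2,5,7-trien-4-ol
Conditions: Me3SnSnMe3 (2 equiv), Pd(PPh3)4 (5 mol%), THF, 50 °C; Et3N-deactivated silica
Reagents that add atoms: hexamethylditin C[Sn](C)(C)[Sn](C)(C)C
Why: Pd-catalysed stannylation of the alkenyl iodide (oxidative addition, Sn–Sn transmetalation, reductive elimination) proceeds with retention of the Z geometry and tolerates the free carbinol.

**Step 7**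
Reactants: 10 4-benzyl-3-propanoyl-1,3-oxazolidin-2-one, using the enantiomer that gives 2S in 12
Product: 12 4-benzyl-3-[(2S)-2-methyl-3-oxopentanoyl]-1,3-oxazolidin-2-one, via lithium (Z)-enolate 11 (not isolated)
Conditions: LDA [LiN(i-Pr)2], THF, −78 °C; then EtCOCl, −78 °C
Reagents that add atoms: propanoyl chloride CCC(Cl)=O
Why: C-acylation of the chelated (Z)-imide enolate occurs on the face opposite the benzyl group (Evans acylation), the chosen auxiliary enantiomer setting 2S, and allylic strain keeps the new stereocentre from enolising.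

**Step 8**
Reactants: 13 (R)-2-methylglycidol [(2R)-(2-methyloxiran-2-yl)methanol]
Product: 14 (2S)-2-methyloxirane-2-carbaldehyde
Conditions: Dess–Martin periodinane, NaHCO3, CH2Cl2, 0 °C; filtered solution used directly
Reagents that add atoms: none
Why: buffered Dess–Martin oxidation gives the volatile epoxy aldehyde without touching the quaternary epoxide carbon, which has no α-hydrogen and cannot epimerise (the descriptor changes from R to S only through the priority rules).

**Step 9**
Reactants: 12 4-benzyl-3-[(2S)-2-methyl-3-oxopentanoyl]-1,3-oxazolidin-2-one; 14 (2S)-2-methyloxirane-2-carbaldehyde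
Product: 16 4-benzyl-3-[(2S,4R,5S)-5-hydroxy-2,4-dimethyl-5-[(2S)-2-methyloxiran-2-yl]-3-oxopentanoyl]-1,3-oxazolidin-2-one, via dicyclohexylboron (E)-enolate 15 (not isolated)
Conditions: Cy2BCl (1.3 equiv), Me2NEt, Et2O, 0 °C; then 14, −78 to −20 °C; H2O2, MeOH, pH 7 buffer, 0 °C
Reagents that add atoms: none
Why: the Evans anti-aldol of the β-ketoimide proceeds through the (E)-boron enolate of the ethyl ketone and a chair Zimmerman–Traxler transition state (4,5-anti), and the C2 methyl stereocentre (C2–H in the enolate plane) directs the enolate face (2,4-anti), giving C6′ (R) and C1′ (S) of the target.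

**Step 10**
Reactants: 16 the anti-aldol adduct
Product: 17 (5R,6S)-4-hydroxy-3,5-dimethyl-6-[(2S)-2-methyloxiran-2-yl]-5,6-dihydro-2H-pyran-2-one (enol form of the β-keto-δ-lactone)
Conditions: DBU (1.2 equiv), CH2Cl2, 0 °C; 1 M aq. HCl wash
Reagents that add atoms: none
Why: intramolecular N-to-O acyl transfer (lactonisation with expulsion of the oxazolidinone) is driven by the acidity of the resulting β-keto lactone and touches no stereocentre other than C3, which becomes the enol carbon.

**Step 11**
Reactants: 17 the β-keto-δ-lactone epoxide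
Product: 18 (1S,4S,6R,7R)-7-(hydroxymethyl)-4,6,7-trimethyl-2-oxabicyclo[2.2.1]heptane-3,5-dione
Conditions: BF3·OEt2 (0.3 equiv), CH2Cl2, −78 to −30 °C; aq. NaHCO3
Reagents that add atoms: none
Why: Proposed new method: Lewis-acid activation of the 2,2-disubstituted epoxide lets the enol carbon C3 of the lactone attack the tertiary epoxide carbon in a 5-exo, SN2-like anti opening from the boat conformer with the epoxide axial; O-alkylation by either enol oxygen or participation of the lactone carbonyl would need a bridgehead double bond and attack at the CH2 terminus is anti-Markovnikov under acid, so C-alkylation at the tertiary carbon is the only low-energy intramolecular path; inversion there relays the glycidol configuration into the quaternary C7′ (methyl syn to the lactone bridge, CH2OH syn to the ketone bridge), the quaternary C4′ forms cis by necessity, and a reversible hemiketal between the new CH2OH and C5′ would be funnelled through its open form in step 12; the closest known reaction types are Lewis-acid-promoted epoxide-opening cyclizations terminated by β-dicarbonyl enols and the acid-induced capture of a tertiary allyl cation by a β-keto-δ-lactone.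

**Step 12**
Reactants: 18 the 7′-hydroxymethyl oxabicycle
Product: 19 (1S,4S,6R,7S)-4,6,7-trimethyl-3,5-dioxo-2-oxabicyclo[2.2.1]heptane-7-carbaldehyde
Conditions: Dess–Martin periodinane, NaHCO3, CH2Cl2, rt
Reagents that add atoms: none
Why: Dess–Martin oxidation of the neopentyl primary alcohol gives an aldehyde with no α-hydrogen and no 1,3-dicarbonyl relationship to the ring carbonyls, so it can neither epimerise nor fragment.

**Step 13**
Reactants: 19 the 7′-carbaldehyde
Product: 20 (2E)-2-methyl-3-[(1S,4S,6R,7S)-4,6,7-trimethyl-3,5-dioxo-2-oxabicyclo[2.2.1]heptan-7-yl]prop-2-enal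
Conditions: Ph3P=C(Me)CHO (3 equiv), toluene, 100 °C
Reagents that add atoms: 2-(triphenylphosphoranylidene)propanal CC(C=O)=P(c1ccccc1)(c1ccccc1)c1ccccc1
Why: Wittig olefination with the neutral stabilised formyl ylide gives the E-trisubstituted enal (C13=C14) without base that could enolise C6′ or open the β-acyloxy ketone.

**Step 14**
Reactants: 20 the enal
Product: 21 (2E,4E)-2,4-dimethyl-5-[(1S,4S,6R,7S)-4,6,7-trimethyl-3,5-dioxo-2-oxabicyclo[2.2.1]heptan-7-yl]penta-2,4-dienal
Conditions: Ph3P=C(Me)CHO (2 equiv), toluene, 90 °C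
Reagents that add atoms: 2-(triphenylphosphoranylidene)propanal CC(C=O)=P(c1ccccc1)(c1ccccc1)c1ccccc1
Why: a second Wittig homologation with the same stabilised ylide installs the E-configured C11=C12 alkene.

**Step 15**
Reactants: 21 the dienal
Product: 22 (1S,4S,6R,7S)-7-[(1E,3E,5Z)-6-iodo-2,4-dimethylhepta-1,3,5-trien-1-yl]-4,6,7-trimethyl-2-oxabicyclo[2.2.1]heptane-3,5-dione
Conditions: EtPPh3I, n-BuLi, THF, rt; I2, −78 °C; NaHMDS [NaN(SiMe3)2], −20 °C; then 21, −78 °C
Reagents that add atoms: ethyltriphenylphosphonium iodide CC[P+](c1ccccc1)(c1ccccc1)c1ccccc1.[I-]; iodine II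
Why: the Stork–Zhao olefination with the α-iodoethylidene ylide is kinetically Z-selective and gives the (Z)-2-iodoalkene (future C9=C10); the aldehyde reacts at −78 °C in preference to the hindered ring ketone.

**Step 16**
Reactants: 9 (2E,4S,5E,7Z)-3,5,7-trimethyl-8-(trimethylstannyl)octa-2,5,7-trien-4-ol; 22 the (Z)-alkenyl iodide
Product: 25 4-epi-shimalactone B [(4S)-epimer of 27], via tetraene 23 (not isolated), via cyclooctatriene 24 (not isolated)
Conditions: Pd(PPh3)4 (10 mol%), CuTC [Cu(O2CC4H3S)] (1.5 equiv), DMF, 0 °C to rt, dark; then 40 °C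
Reagents that add atoms: none
Why: The Stille coupling (oxidative addition of zerovalent palladium to the C–I bond of 22, Cu-assisted transmetalation of 9 and reductive elimination, each with retention of alkene geometry) forms the C8–C9 bond and delivers the (5E,7Z,9Z,11E)-tetraene 23, which undergoes 8π conrotatory electrocyclization (C5–C12 bond, cyclooctatriene 24) and then 6π disrotatory electrocyclization (C6–C11 bond) to the bicyclo[4.2.0]octa-2,4-diene. The closest known reaction type is the Stille coupling/8π–6π electrocyclization cascade of tetramethylated (E,Z,Z,E)-tetraenes to bicyclo[4.2.0]octadienes. The eight-membered ring closes by thermal conrotation and is transient, whereas the six-membered ring and the cyclobutane close together by thermal disrotation across C6–C11, so the cyclobutane is completed only in this last bond formation. C5 and C12 are set in the conrotatory step: the E,Z,Z,E geometry forces the carbinol substituent and the propenyl chain trans, and the (4S)-carbinol on the terminus chooses the helix by placing its butenyl group anti to the forming C5–C12 bond, OH next to C6–H and H next to the inside C5 methyl, which should give (5S,12R) (a 4R carbinol should favour the mirror-image core). C6 and C11 are set cis by disrotation, through the boat of 24 that keeps the cyclohexadiene on the face of the C5 methyl and the C12 chain and away from the bulky carbinol. The step needs intact Z geometry at C7=C8 and C9=C10 (mild Cu-promoted coupling in the dark), site selectivity for the C5–C12 over the C7–C14 tetraene (only the former has two central Z alkenes) and helical selectivity (the C4 stereocentre).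

**Step 17**
Reactants: 25 4-epi-shimalactone B
Product: 26 4-dehydroshimalactone B (C4 ketone)
Conditions: Dess–Martin periodinane, NaHCO3, CH2Cl2, 0 °C to rt
Reagents that add atoms: none
Why: buffered Dess–Martin oxidation of the allylic carbinol removes the relay stereocentre after it has done its work, leaving the diene, ketone and lactone untouched.

**Step 18**
Reactants: 26 4-dehydroshimalactone B
Product: 27 shimalactone B
Conditions: (S)-Me-CBS [(S)-1-methyl-3,3-diphenyltetrahydro-1H,3H-pyrrolo[1,2-c][1,3,2]oxazaborole] (0.5 equiv), catecholborane (2 equiv), toluene, −78 °C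
Reagents that add atoms: none
Why: Corey–Bakshi–Shibata reduction under reagent control, with the quaternary cyclobutyl carbon as the large group and the methylbutenyl group as the small one, should deliver hydride to the face that gives 4R; the enone should react before the more hindered and less basic ring ketone C5′, and the substrate itself offers no bias because C6 and C12 are locally near-equivalent.

**Compound list**
1 | prop-2-yn-1-ol | C#CCO | starting material
2 | bromomagnesium (Z)-3-(bromomagnesio)-2-methylprop-2-en-1-olate | Br[Mg]OC/C(C)=C\[Mg]Br | intermediate (not isolated)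
3 | (Z)-3-iodo-2-methylprop-2-en-1-ol | OC/C(C)=C\I | intermediate
4 | (Z)-3-iodo-2-methylprop-2-enal | O=C/C(C)=C\I | intermediate (not isolated)
5 | ethyl (2E,4Z)-5-iodo-2,4-dimethylpenta-2,4-dienoate | CCOC(=O)/C(C)=C/C(C)=C\I | intermediate
6 | (2E,4Z)-5-iodo-2,4-dimethylpenta-2,4-dien-1-ol | OC/C(C)=C/C(C)=C\I | intermediate
7 | (2E,4Z)-5-iodo-2,4-dimethylpenta-2,4-dienal | O=C/C(C)=C/C(C)=C\I | intermediate
8 | (2E,4S,5E,7Z)-8-iodo-3,5,7-trimethylocta-2,5,7-trien-4-ol | C/C=C(\C)[C@H](O)/C(C)=C/C(C)=C\I | intermediate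
9 | (2E,4S,5E,7Z)-3,5,7-trimethyl-8-(trimethylstannyl)octa-2,5,7-trien-4-ol | C/C=C(\C)[C@H](O)/C(C)=C/C(C)=C\[Sn](C)(C)C | intermediate
10 | 4-benzyl-3-propanoyl-1,3-oxazolidin-2-one (one enantiomer; configuration of the auxiliary not encoded in the SMILES of 10–12, 15, 16 and F1) | CCC(=O)N1C(Cc2ccccc2)COC1=O | starting material
11 | lithium (Z)-enolate of 10 | C/C=C(\O[Li])N1C(Cc2ccccc2)COC1=O | intermediate (not isolated)
12 | 4-benzyl-3-[(2S)-2-methyl-3-oxopentanoyl]-1,3-oxazolidin-2-one | CCC(=O)[C@H](C)C(=O)N1C(Cc2ccccc2)COC1=O | intermediate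
13 | (R)-2-methylglycidol | C1O[C@]1(C)CO | starting material
14 | (2S)-2-methyloxirane-2-carbaldehyde | C1O[C@]1(C)C=O | intermediate
15 | dicyclohexylboron (E)-enolate of 12 (ethyl ketone side) | C/C=C(/OB(C1CCCCC1)C1CCCCC1)[C@H](C)C(=O)N1C(Cc2ccccc2)COC1=O | intermediate (not isolated)
16 | 4-benzyl-3-[(2S,4R,5S)-5-hydroxy-2,4-dimethyl-5-[(2S)-2-methyloxiran-2-yl]-3-oxopentanoyl]-1,3-oxazolidin-2-one | C1O[C@]1(C)[C@@H](O)[C@@H](C)C(=O)[C@H](C)C(=O)N1C(Cc2ccccc2)COC1=O | intermediate
17 | (5R,6S)-4-hydroxy-3,5-dimethyl-6-[(2S)-2-methyloxiran-2-yl]-5,6-dihydro-2H-pyran-2-one | C1O[C@]1(C)[C@H]2OC(=O)C(C)=C(O)[C@@H]2C | intermediate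
18 | (1S,4S,6R,7R)-7-(hydroxymethyl)-4,6,7-trimethyl-2-oxabicyclo[2.2.1]heptane-3,5-dione | OC[C@]1(C)[C@H]2OC(=O)[C@]1(C)C(=O)[C@@H]2C | intermediate
19 | (1S,4S,6R,7S)-4,6,7-trimethyl-3,5-dioxo-2-oxabicyclo[2.2.1]heptane-7-carbaldehyde | O=C[C@]1(C)[C@H]2OC(=O)[C@]1(C)C(=O)[C@@H]2C | intermediate
20 | (2E)-2-methyl-3-[(1S,4S,6R,7S)-4,6,7-trimethyl-3,5-dioxo-2-oxabicyclo[2.2.1]heptan-7-yl]prop-2-enal | O=C/C(C)=C/[C@]1(C)[C@H]2OC(=O)[C@]1(C)C(=O)[C@@H]2C | intermediate
21 | (2E,4E)-2,4-dimethyl-5-[(1S,4S,6R,7S)-4,6,7-trimethyl-3,5-dioxo-2-oxabicyclo[2.2.1]heptan-7-yl]penta-2,4-dienal | O=C/C(C)=C/C(C)=C/[C@]1(C)[C@H]2OC(=O)[C@]1(C)C(=O)[C@@H]2C | intermediate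
22 | (1S,4S,6R,7S)-7-[(1E,3E,5Z)-6-iodo-2,4-dimethylhepta-1,3,5-trien-1-yl]-4,6,7-trimethyl-2-oxabicyclo[2.2.1]heptane-3,5-dione | I\C(C)=C/C(C)=C/C(C)=C/[C@]1(C)[C@H]2OC(=O)[C@]1(C)C(=O)[C@@H]2C | intermediate
23 | open-chain (2E,4S,5E,7Z,9Z,11E,13E)-hexaene carbinol (the C5–C12 tetraene) attached at C14 to C7′ of the oxabicycle | C/C=C(\C)[C@H](O)/C(C)=C/C(C)=C\C(C)=C/C(C)=C/C(C)=C/[C@]1(C)[C@H]2OC(=O)[C@]1(C)C(=O)[C@@H]2C | intermediate (not isolated)
24 | cycloocta-1,3,5-triene with sp3 C5 (methyl, carbinol) and C12 (H, propenyl chain) trans, ring alkenes C6=C7, C8=C9, C10=C11 all cis | C/C=C(\C)[C@H](O)[C@@]1(C)C=C(C)C=C(C)C=C(C)[C@@H]1/C(C)=C/[C@]1(C)[C@H]2OC(=O)[C@]1(C)C(=O)[C@@H]2C | intermediate (not isolated)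
25 | 4-epi-shimalactone B (4S,5S,6R,11S,12S) | C/C=C(\C)[C@H](O)[C@@]1(C)[C@@H]2C(C)=CC(C)=C[C@]2(C)[C@@H]1/C(C)=C/[C@]1(C)[C@H]2OC(=O)[C@]1(C)C(=O)[C@@H]2C | intermediate
26 | 4-dehydroshimalactone B (C4 ketone) | C/C=C(\C)C(=O)[C@@]1(C)[C@@H]2C(C)=CC(C)=C[C@]2(C)[C@@H]1/C(C)=C/[C@]1(C)[C@H]2OC(=O)[C@]1(C)C(=O)[C@@H]2C | intermediate
27 | shimalactone B (4R,5S,6R,11S,12S; oxabicycle 1′S,4′S,6′R,7′S) | C/C=C(\C)[C@@H](O)[C@@]1(C)[C@@H]2C(C)=CC(C)=C[C@]2(C)[C@@H]1/C(C)=C/[C@]1(C)[C@H]2OC(=O)[C@]1(C)C(=O)[C@@H]2C | target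

**Step count**
Total: 18 steps. Longest linear sequence: 11 steps (7, 9, 10, 11, 12, 13, 14, 15, 16, 17, 18).

**Steps most likely to fail**

Step 11 (proposed new method). The activated tertiary epoxide may collapse by 1,2-hydride shift or proton loss faster than the enol captures it, or capture may be slow because the boat conformer with the axial epoxide is poorly populated. The fallback uses known chemistry and sets out from 12. The same anti-aldol (Cy2BCl, Me2NEt) with commercial (E)-4-acetoxy-2-methylbut-2-enal should give the allylic acetate adduct 4-benzyl-3-[(2S,4R,5S,6E)-8-acetoxy-5-hydroxy-2,4,6-trimethyl-3-oxooct-6-enoyl]-1,3-oxazolidin-2-one F1. DBU-mediated acyl transfer should then give the lactone (5R,6S)-6-[(2E)-4-acetoxybut-2-en-2-yl]-4-hydroxy-3,5-dimethyl-5,6-dihydro-2H-pyran-2-one F2. An intramolecular Tsuji–Trost allylation (Pd(PPh3)4 cat., THF, rt) should close the cyclopentanone ring at the tertiary allyl terminus, the seven-membered alternative being disfavoured, to give (1S,4S,6R,7S)-7-ethenyl-4,6,7-trimethyl-2-oxabicyclo[2.2.1]heptane-3,5-dione F3. Here C7′ is set by the cyclization transition state and not by relay, so its epimer may have to be separated. Ozonolysis (O3, CH2Cl2, −78 °C; Me2S) returns the route at aldehyde 19.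

Step 16. The C4 carbinol may bias the helical sense of conrotation too weakly or in the unexpected direction, and a slow coupling of two hindered Z-alkenyl partners would allow Z/E scrambling before cyclization. The fallback abandons the relay and sets out from 9. MnO2 oxidation should give (2E,5E,7Z)-3,5,7-trimethyl-8-(trimethylstannyl)octa-2,5,7-trien-4-one F4. Its coupling with 22 under the conditions of step 16 should give, through the same cascade and without any bias from C4, enone 26 together with its helical diastereomer (5R,6S,11R,12R)-4-dehydro compound F5. F5 is removed by chromatography and the route is rejoined at 26.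

Step 18. Hydride delivery may not distinguish the two faces of a ketone flanked by a quaternary carbon and a branched alkenyl group, and the ring ketone C5′ may be reduced competitively. The fallback avoids the inversion and sets out from 7. Alkenylzinc addition with (+)-MIB should give (2E,4R,5E,7Z)-8-iodo-3,5,7-trimethylocta-2,5,7-trien-4-ol F6, and stannylation as in step 6 should give (2E,4R,5E,7Z)-3,5,7-trimethyl-8-(trimethylstannyl)octa-2,5,7-trien-4-ol F7. Coupling of F7 with 22 at 60 °C should give target 27 directly as the minor helical diastereomer beside the (4R,5R,6S,11R,12R)-diastereomer F8. The two are separated by preparative HPLC and the route is rejoined at 27.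

**Further compounds**
F1 | step 11 | 4-benzyl-3-[(2S,4R,5S,6E)-8-acetoxy-5-hydroxy-2,4,6-trimethyl-3-oxooct-6-enoyl]-1,3-oxazolidin-2-one | CC(=O)OC/C=C(\C)[C@@H](O)[C@@H](C)C(=O)[C@H](C)C(=O)N1C(Cc2ccccc2)COC1=O
F2 | step 11 | (5R,6S)-6-[(2E)-4-acetoxybut-2-en-2-yl]-4-hydroxy-3,5-dimethyl-5,6-dihydro-2H-pyran-2-one | CC(=O)OC/C=C(\C)[C@H]1OC(=O)C(C)=C(O)[C@@H]1C
F3 | step 11 | (1S,4S,6R,7S)-7-ethenyl-4,6,7-trimethyl-2-oxabicyclo[2.2.1]heptane-3,5-dione | C=C[C@]1(C)[C@H]2OC(=O)[C@]1(C)C(=O)[C@@H]2C
F4 | step 16 | (2E,5E,7Z)-3,5,7-trimethyl-8-(trimethylstannyl)octa-2,5,7-trien-4-one | C/C=C(\C)C(=O)/C(C)=C/C(C)=C\[Sn](C)(C)C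
F5 | step 16 | (5R,6S,11R,12R)-diastereomer of 26 | C/C=C(\C)C(=O)[C@]1(C)[C@H]2C(C)=CC(C)=C[C@@]2(C)[C@H]1/C(C)=C/[C@]1(C)[C@H]2OC(=O)[C@]1(C)C(=O)[C@@H]2C
F6 | step 18 | (2E,4R,5E,7Z)-8-iodo-3,5,7-trimethylocta-2,5,7-trien-4-ol | C/C=C(\C)[C@@H](O)/C(C)=C/C(C)=C\I
F7 | step 18 | (2E,4R,5E,7Z)-3,5,7-trimethyl-8-(trimethylstannyl)octa-2,5,7-trien-4-ol | C/C=C(\C)[C@@H](O)/C(C)=C/C(C)=C\[Sn](C)(C)C
F8 | step 18 | (4R,5R,6S,11R,12R)-diastereomer of 27 | C/C=C(\C)[C@@H](O)[C@]1(C)[C@H]2C(C)=CC(C)=C[C@@]2(C)[C@H]1/C(C)=C/[C@]1(C)[C@H]2OC(=O)[C@]1(C)C(=O)[C@@H]2C
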